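## The problem

CNP0185847.2 (22) is a ten-membered carbocycle. Its ring carbons are numbered here C1–C10: C1 is the ring-oxirane carbon that carries the acetoxymethyl group (C15), C4=C5 is the ring-cis (Z) double bond with the methyl group on C5, C6 is the ketone, C8 is the spiro carbon and C10 is the second carbon of the ring oxirane. The exocyclic oxirane carbon C11 carries a methyl group and the second acetoxymethyl group (C12).

A synthesis must close a strained medium ring that holds a conjugated Z-enone and, in the end, two oxiranes. The four stereocentres form two pairs, C1/C10 and C8/C11. Within each pair the relative configuration is simply the geometry of a parent alkene (C2 cis to C9 across C1=C10; C12 cis to C7 across C8=C11). The pairs are separated by C9 on a flexible ring, so neither can be relied on to control the other; each needs its own reagent control. Both oxiranes correspond to allylic-alcohol epoxidation with the same tartrate sense.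

The fragile element is the β,γ-epoxy ketone C6–C7–C8. Base can open the oxirane by elimination through the C7 enolate (in a six-membered precursor this would end in a phenol), and acid can ionise the fully substituted C8/C11 oxirane.

The feature that makes the key step possible is the 1,5-diene hidden in the ring. C1=C10 (before epoxidation) and C4=C5 are separated by the two methylenes C2 and C3. The ring is therefore the cycloreversion product of a cyclobutane C5–C10–C1–C4 that is shared by a cyclohexanone (C5–C10) and a second cyclobutane (C1–C4).

## Retrosynthesis

**22 ⇒ 21 ⇒ 20.** The two acetyl C–O bonds and the two C–O bonds of the C1/C10 oxirane are cut first. This oxirane has to come last, because C1=C10 only exists once the ring has been expanded, and it would not survive the heat of that expansion. The diol 20 has a single allylic alcohol (C15), so a hydroxyl-directed asymmetric epoxidation can address C1=C10 while the electron-poor enone bond and the non-allylic C12 alcohol stay out of play. The forward step must override whatever facial bias the folded ring has.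

**20 ⇒ 19 ⇒ 18 ⇒ 17.** After desilylation is undone (20 ⇒ 19) and the enone bond is allowed to be ring-trans (19 ⇒ 18), the ring is contracted: C5 is joined to C10 and C1 to C4, giving the tricyclic ketone 17. Compared with any macrocyclisation, this turns the ten-membered ring into a six-membered ring plus a four-membered ring and needs no high dilution. The forward thermolysis must cleave C5–C10 and not C2–C3, must stop before the 1,5-diene undergoes Cope rearrangement, and must leave C1=C10 ring-cis. The enone bond can be corrected afterwards because it is conjugated.

**17 ⇒ 12 + 16.** The bonds C4–C5 and C1–C10 are cut in the sense of a [2+2] cycloaddition. This gives the 2-methylcyclohexenone 12, which already holds the C8/C11 oxirane, and the cyclobutene 16. It is the most simplifying cut in the plan: two ring C–C bonds and the whole C1–C4/C15 segment arrive in one step from a trivially made partner. The forward reaction must be head-to-tail (substituted cyclobutene carbon to the enone β-carbon C10).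

**12 ⇒ 11.** The C5=C10 double bond is cut by ring-closing metathesis. Building the C8=C11 alkene on a preformed cyclohexenone was rejected: an exocyclic alkene there has no handle to tell C7 from C9, and the dienone would aromatise. In the open chain the two arms on C8 are different groups, so the oxirane configuration can be set before the ring exists. The forward step must close onto a 1,1-disubstituted enone alkene under neutral conditions.

**11 ⇒ 10 ⇒ 9 ⇒ 8.** The C5–C6 bond is cut (isopropenyl Grignard reagent onto a Weinreb amide), the silyl group is removed, and the C8/C11 oxirane is traced to the tetrasubstituted allylic alcohol 8. Epoxidising at this stage, on a small acyclic alcohol with one allylic hydroxyl, gives the cleanest reagent control available in the route. The forward epoxidation must deliver oxygen to the face that makes C11 (R), and the geometry of 8 (C7 cis to C12) then fixes C8.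

**8 ⇒ 7 ⇒ 5.** The amide C–N bond is cut back to the lactone 7, and the C7–C8 bond of 7 is cut to the alkenyl iodide 5 and a zinc ester enolate. The six-membered lactone is the device that secures the alkene geometry: only the isomer with C7 cis to C12 can close it, and opening it with the aminoaluminium reagent releases exactly the allylic alcohol needed next. The coupling must proceed with retention at a hindered sp2 carbon.

**5 ⇒ 3 ⇒ 1 + 2.** The C11–CH3 and C8–I bonds are cut in the sense of an anti-carbomagnesiation of the propargylic alcohol 3 followed by iodinolysis. 3 comes from propargyl alcohol 1 and allyl bromide 2. The hydroxyl group fixes both the regiochemistry (methyl to the proximal carbon) and the geometry (metal, then iodine, cis to CH2OH).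

**16 ⇒ 15 ⇒ 14 ⇒ 13.** The cyclobutene is taken back through alcohol 15 and acid 14 to commercial bromo ester 13 by silylation, hydride reduction and dehydrobromination.

## Roads not taken

**Alternative 1:** The ring is cut at C5–C6. An open-chain (Z)-alkenyl iodide aldehyde A1 would be closed with CrCl2 (divalent chromium) and catalytic NiCl2 to the macrocyclic trienol A2, as a mixture at the C6 carbinol. Oxidation and desilylation would then lead to the trienone diol A3 of Alternative 2.

- Merits: the chromium reagent attacks only the aldehyde and keeps the Z geometry of the iodide. All three alkene geometries are fixed and checkable in the acyclic precursor. In this respect the road is better than the chosen one, which has to get its alkene geometry out of a thermolysis.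
- Weak points: a ten-membered ring is closed by a bimolecular-type C–C bond formation, which means high dilution, a large excess of chromium salt and transannular strain in the transition state. A1 needs three stereodefined tri- and tetrasubstituted alkenes in one chain, plus an aldehyde whose α-methylene is flanked by the C8=C11 alkene and slips easily into conjugation. Oxidation and both epoxidations still remain on a macrocyclic triene.
- Comparison: the chosen plan offers a ring made from existing rings with two C–C bonds formed at once, only one stereodefined acyclic alkene to prepare, and the C8/C11 oxirane in place before any ring exists.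

**Alternative 2:** Four C–O bonds are cut. Ti(OiPr)4, D-(−)-diethyl tartrate and tert-butyl hydroperoxide would epoxidise C1=C10 and C8=C11 of the trienone diol A3 in one operation to the diepoxy diol A4 (identical with 21).

- Merits: both allylic alcohols call for the same tartrate, the enone bond is inert to the reagent, and the endgame could not be shorter. At the epoxidation stage this road is one step better than the chosen plan.
- Weak points: the cut says nothing about how the ring of A3 is made. A3 keeps the C8=C11 alkene between two doubly activated methylenes (C7 next to the ketone, C9 between two alkenes), so it invites conjugation. Two titanium-bound alcohols on one flexible ring must each be matched to the catalyst, and neither selectivity can be checked separately.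
- Comparison: the chosen plan spends one more epoxidation step. In return the first epoxidation runs on the small acyclic alcohol 8, and the second runs on a ring that has only one allylic alcohol.

**Alternative 3:** The ring is cut at C3–C4. The vinyl group (C2=C3) on the C1 oxirane of the diepoxide A5 would be hydroborated with 9-BBN at C3. The alkylborane would then couple with the (Z)-β-iodoenone at C4 under Pd(dppf)Cl2 (reduced in situ to zerovalent palladium) and mild base, giving the bis-silyl ether A6 of the diepoxy ketone.

- Merits: this is the most convergent road. Both oxiranes are made under acyclic reagent control, the sp3–sp2 coupling keeps the Z geometry, and only desilylation and acetylation follow ring closure. In post-cyclisation step count and in certainty of geometry it is better than the chosen plan.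
- Weak points: A5 is a vinyl oxirane, which zerovalent palladium can ionise and boranes can open. 9-BBN must pick the vinyl group in the presence of a ketone and an iodoenone. The aqueous base needed for transmetalation meets a β,γ-epoxy ketone (elimination) and a β-iodoenone (addition–elimination). The ten-membered ring must close through a palladacycle that already contains two rigid oxiranes.
- Comparison: the chosen plan has no organometallic macrocyclisation in the presence of both oxiranes, and its ring expansion is driven by release of about two cyclobutanes' worth of strain rather than opposed by ring strain.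

Key step: step 12

## Route

Remark on the chemistry: 17 is drawn as the diastereomer in which the cyclobutene has added to the enone face opposite C11. The other facial isomer would converge on the same 18, because C1, C4, C5 and C10 lose their configuration in step 13.

Step 1
Reactants: 1 prop-2-yn-1-ol; 2 3-bromoprop-1-ene
Product: 3 hex-5-en-2-yn-1-ol
Conditions: CuI (10 mol%), K2CO3, Bu4NI (cat.), DMF, rt
Reagents that add atoms: none
Why: Copper-catalysed coupling of a terminal alkyne with an allylic halide (copper acetylide displacement) should give the skipped enyne; no stereocentre is formed.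

Step 2
Reactants: 3 hex-5-en-2-yn-1-ol
Product: 5 (2Z)-3-iodo-2-methylhexa-2,5-dien-1-ol, via cyclic alkenylmagnesium alkoxide 4 (not isolated)
Conditions: MeMgBr (3.5 equiv), CuI (15 mol%), THF, 0 °C → 40 °C; then I2, −40 → 0 °C; aq. Na2S2O3
Reagents that add atoms: methylmagnesium bromide, C[Mg]Br; iodine, II
Why: Copper-catalysed anti-carbomagnesiation of a propargylic alkoxide: methyl is delivered to the alkyne carbon next to CH2OH and magnesium stays on the distal carbon inside a five-membered chelate (4), so methyl and metal are trans. Iodinolysis with retention puts iodine cis to CH2OH, the geometry that later places C7 cis to C12.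

Step 3
Reactants: 5 (2Z)-3-iodo-2-methylhexa-2,5-dien-1-ol
Product: 7 5-methyl-4-(prop-2-en-1-yl)-3,6-dihydro-2H-pyran-2-one, via hydroxy ester 6 (not isolated)
Conditions: BrZnCH2CO2Et (2.5 equiv, preformed in THF), Pd(P(t-Bu)3)2 (5 mol%), THF, 50 °C; then PPTS (cat.), PhMe, 50 °C
Reagents that add atoms: bromo(2-ethoxy-2-oxoethyl)zinc (Reformatsky reagent), CCOC(=O)C[Zn]Br
Why: Negishi coupling of a zinc ester enolate with an alkenyl iodide should proceed with retention at the sp2 carbon. The cis hydroxymethyl group then lactonises, which only the required Z isomer can do, so ring closure both proves and locks the geometry.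

Step 4
Reactants: 7 5-methyl-4-(prop-2-en-1-yl)-3,6-dihydro-2H-pyran-2-one
Product: 8 (3Z)-5-hydroxy-N-methoxy-N,4-dimethyl-3-(prop-2-en-1-yl)pent-3-enamide
Conditions: MeNH(OMe)·HCl, AlMe3, CH2Cl2, 0 °C → rt; aq. KNaC4H4O6 (potassium sodium tartrate)
Reagents that add atoms: N,O-dimethylhydroxylamine hydrochloride, CNOC.Cl
Why: Weinreb aminolysis of a lactone with the aluminium amide, which is Lewis acidic and not basic, so the β,γ-double bond should not migrate. It frees the allylic alcohol needed for epoxidation and turns C6 into an acyl donor that takes up a single equivalent of Grignard reagent.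

Step 5
Reactants: 8 (3Z)-5-hydroxy-N-methoxy-N,4-dimethyl-3-(prop-2-en-1-yl)pent-3-enamide
Product: 9 2-[(2S,3R)-3-(hydroxymethyl)-3-methyl-2-(prop-2-en-1-yl)oxiran-2-yl]-N-methoxy-N-methylacetamide
Conditions: Ti(OiPr)4 (10 mol%), D-(−)-diethyl tartrate (12 mol%), t-BuOOH, 4 Å MS, CH2Cl2, −20 °C; non-acidic work-up
Reagents that add atoms: tert-butyl hydroperoxide, CC(C)(C)OO
Why: Sharpless asymmetric epoxidation: the D-(−)-tartrate catalyst should deliver oxygen to the face that makes the carbinol-bearing carbon C11 (R). Addition is syn and C7 is cis to C12 in 8, so C8 follows as (S). The electron-rich tetrasubstituted allylic alcohol reacts, and the terminal allyl group, which is not an allylic alcohol, is left alone.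

Step 6
Reactants: 9 2-[(2S,3R)-3-(hydroxymethyl)-3-methyl-2-(prop-2-en-1-yl)oxiran-2-yl]-N-methoxy-N-methylacetamide
Product: 10 2-[(2S,3R)-3-({[tert-butyl(dimethyl)silyl]oxy}methyl)-3-methyl-2-(prop-2-en-1-yl)oxiran-2-yl]-N-methoxy-N-methylacetamide
Conditions: TBSCl, imidazole, CH2Cl2, 0 °C → rt
Reagents that add atoms: tert-butyldimethylsilyl chloride, CC(C)(C)[Si](C)(C)Cl
Why: Silylation of the primary alcohol protects C12 for the Grignard step, the photochemistry and the thermolysis; no stereocentre is touched.

Step 7
Reactants: 10 2-[(2S,3R)-3-({[tert-butyl(dimethyl)silyl]oxy}methyl)-3-methyl-2-(prop-2-en-1-yl)oxiran-2-yl]-N-methoxy-N-methylacetamide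
Product: 11 1-[(2S,3R)-3-({[tert-butyl(dimethyl)silyl]oxy}methyl)-3-methyl-2-(prop-2-en-1-yl)oxiran-2-yl]-3-methylbut-3-en-2-one
Conditions: CH2=C(CH3)MgBr, THF, −20 → 0 °C; inverse quench into cold aq. NH4Cl
Reagents that add atoms: isopropenylmagnesium bromide, CC(=C)[Mg]Br
Why: Weinreb ketone synthesis: the alkenyl Grignard reagent adds once and the chelated tetrahedral adduct persists until the quench, so the β,γ-epoxy ketone is never exposed to base as a free enolisable ketone. The cold inverse quench keeps the liberated amine from adding to the enone.

Step 8
Reactants: 11 1-[(2S,3R)-3-({[tert-butyl(dimethyl)silyl]oxy}methyl)-3-methyl-2-(prop-2-en-1-yl)oxiran-2-yl]-3-methylbut-3-en-2-one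
Product: 12 (2R,3S)-2-({[tert-butyl(dimethyl)silyl]oxy}methyl)-2,6-dimethyl-1-oxaspiro[2.5]oct-6-en-5-one
Conditions: second-generation Grubbs catalyst RuCl2(=CHPh)(PCy3)(H2IMes) (5 mol%), CH2Cl2, 40 °C
Reagents that add atoms: none
Why: Ring-closing metathesis: the ruthenium carbene should load at the monosubstituted allyl alkene and close onto the 1,1-disubstituted enone alkene, giving the trisubstituted cyclohexenone with loss of ethene. The quaternary C8 favours closure, and the neutral medium spares the β,γ-epoxy ketone, whose base-induced opening would end in a phenol.

Step 9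
Reactants: 13 ethyl 1-bromocyclobutane-1-carboxylate
Product: 14 cyclobut-1-ene-1-carboxylic acid
Conditions: KOH (powder), PhMe, reflux; then aq. HCl
Reagents that add atoms: potassium hydroxide, [K+].[OH-]
Why: Dehydrobromination (E2) and saponification in one operation; this is the established preparation of the acid.

Step 10
Reactants: 14 cyclobut-1-ene-1-carboxylic acid
Product: 15 (cyclobut-1-en-1-yl)methanol
Conditions: LiAlH4, Et2O, 0 °C
Reagents that add atoms: none
Why: Hydride reduction of the conjugated acid should go 1,2 to the allylic alcohol; at 0 °C the ring alkene is not expected to be hydroaluminated.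

Step 11
Reactants: 15 (cyclobut-1-en-1-yl)methanol
Product: 16 tert-butyl[(cyclobut-1-en-1-yl)methoxy]dimethylsilane
Conditions: TBSCl, imidazole, CH2Cl2, 0 °C → rt
Reagents that add atoms: tert-butyldimethylsilyl chloride, CC(C)(C)[Si](C)(C)Cl
Why: Silylation gives a non-volatile, electron-rich 1-alkylcyclobutene that does not absorb above 300 nm.

Step 12
Reactants: 12 (2R,3S)-2-({[tert-butyl(dimethyl)silyl]oxy}methyl)-2,6-dimethyl-1-oxaspiro[2.5]oct-6-en-5-one; 16 tert-butyl[(cyclobut-1-en-1-yl)methoxy]dimethylsilane
Product: 17 cis-anti-cis tricyclic photoadduct (cyclohexanone C5–C10 fused at C5–C10 to the central cyclobutane C5–C10–C1–C4, which shares C1–C4 with the cyclobutane C1–C2–C3–C4; C5 methyl, C1 CH2OTBS; cyclobutane on the cyclohexanone face that carries the oxirane oxygen; C8 and C11 as in 12)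
Conditions: hν (366 nm, Pyrex), 16 (5 equiv), CH2Cl2, −40 °C, degassed
Reagents that add atoms: none
Why: The enone is excited (n→π*) and crosses to its triplet, which adds to the cyclobutene through a triplet 1,4-diradical that closes after spin inversion; the closest known reaction type is the [2+2] photocycloaddition of cyclohex-2-enones to cyclobutenes, which gives tricyclo[4.4.0.0(2,5)]decanones. The one new ring, the central cyclobutane C5–C10–C1–C4, closes by stepwise radical combination and carries both new bonds, C4–C5 and C1–C10. C1 and C4 are cis because they are tied in the four-membered ring of 16; C5 and C10 should be cis because a trans-fused cyclobutane on a six-membered ring that is in turn fused to a second cyclobutane is too strained to close; the anti arrangement follows from the cyclobutene approaching with its CH2CH2 bridge turned away from the cyclohexanone ring. The face of the enone is chosen by the spiro centre C8, attack being expected anti to the bulkier C11 arm, but this choice is without consequence because C1, C4, C5 and C10 all become sp2 in step 13. The selectivity that matters is head-to-tail regiochemistry (C1 to C10, C4 to C5): it is favoured electronically for an electron-rich 1-alkylcyclobutene and, more strongly, sterically, since the alternative would join the two fully substituted carbons C1 and C5. C8 and C11 are spectators. Irradiation above 350 nm, low temperature and an excess of 16 should keep the product ketone from absorbing and the enone from dimerising.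

Step 13
Reactants: 17 cis-anti-cis tricyclic photoadduct
Product: 18 (2R,3S,6E,10E)-2,10-bis({[tert-butyl(dimethyl)silyl]oxy}methyl)-2,6-dimethyl-1-oxaspiro[2.9]dodeca-6,10-dien-5-one (C1=C10 ring-cis, C4=C5 ring-trans)
Conditions: PhMe (0.01 M, degassed), base-washed sealed tube, 185 °C, stopped before full conversion; 17 recycled
Reagents that add atoms: none
Why: Thermal cycloreversion of the bicyclo[2.2.0]hexane unit: the central C1–C4 bond breaks first to a cyclohexane-1,4-diyl, which should fragment at C5–C10 and not at C2–C3 because only that scission develops the conjugated enone. Fragmentation from the chair diyl gives one ring-cis and one ring-trans double bond; the chair in which C1 has inverted keeps the CH2OSi-bearing carbon away from the substituents on C8, so C1=C10 should emerge ring-cis and the enone bond ring-trans. High dilution, base-washed glass and interruption before full conversion limit Cope rearrangement of the 1,5-diene and acid-induced opening of the oxirane.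

Step 14
Reactants: 18 (2R,3S,6E,10E)-dienone
Product: 19 (2R,3S,6Z,10E)-2,10-bis({[tert-butyl(dimethyl)silyl]oxy}methyl)-2,6-dimethyl-1-oxaspiro[2.9]dodeca-6,10-dien-5-one (both ring double bonds ring-cis)
Conditions: I2 (5 mol%), NaHCO3 (solid), PhH, rt, visible light
Reagents that add atoms: none
Why: Iodine-atom-catalysed E/Z equilibration: iodine atoms add reversibly to the β-carbon C4 of the enone and allow rotation about C4–C5, so the strained ring-trans enone should drain to the ring-cis isomer. The β-iodo radical loses iodine far faster than it could attack C1=C10 across the ring, and the unconjugated C1=C10 bond is not expected to react at room temperature.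

Step 15
Reactants: 19 (2R,3S,6Z,10E)-dienone bis-silyl ether
Product: 20 (2R,3S,6Z,10E)-2,10-bis(hydroxymethyl)-2,6-dimethyl-1-oxaspiro[2.9]dodeca-6,10-dien-5-one
Conditions: Bu4NF, AcOH (1:1), THF, 0 °C → rt
Reagents that add atoms: none
Why: Buffered fluoride desilylation removes both primary silyl ethers; the acetic acid keeps the medium from becoming basic enough to open the β,γ-epoxy ketone by elimination.

Step 16
Reactants: 20 (2R,3S,6Z,10E)-2,10-bis(hydroxymethyl)-2,6-dimethyl-1-oxaspiro[2.9]dodeca-6,10-dien-5-one
Product: 21 diepoxy diol (20 with a (1R,10R)-oxirane across C1–C10; C8 S, C11 R; Z-enone; C12 and C15 hydroxymethyl groups)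
Conditions: Ti(OiPr)4 (20 mol%), D-(−)-diethyl tartrate (24 mol%), t-BuOOH, 4 Å MS, CH2Cl2, −20 °C; non-acidic work-up
Reagents that add atoms: tert-butyl hydroperoxide, CC(C)(C)OO
Why: Sharpless asymmetric epoxidation directed by the C15 hydroxyl: C9 is trans to CH2OH, the best substrate pattern, and the D-(−)-tartrate catalyst should deliver oxygen to the face that gives (1R,10R), the same sense as in step 5. The enone bond is electron-poor and the C12 alcohol is not allylic, so neither should compete.

Step 17
Reactants: 21 diepoxy diol
Product: 22 CNP0185847.2 (diacetate of 21)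
Conditions: Ac2O, pyridine, DMAP (cat.), CH2Cl2, 0 °C
Reagents that add atoms: acetic anhydride, CC(=O)OC(C)=O
Why: DMAP-catalysed acetylation of the two primary alcohols under mild, weakly basic conditions; no stereocentre is affected.

## Compound list

1 | prop-2-yn-1-ol | C#CCO | starting material
2 | 3-bromoprop-1-ene | C=CCBr | starting material
3 | hex-5-en-2-yn-1-ol | OCC#CCC=C | intermediate
4 | cyclic alkenylmagnesium alkoxide (4-methyl-3-(prop-2-en-1-yl)-2,5-dihydro-1,2-oxamagnesole) | C=CCC1=C(C)CO[Mg]1 | intermediate (not isolated)
5 | (2Z)-3-iodo-2-methylhexa-2,5-dien-1-ol | OC/C(C)=C(\I)CC=C | intermediate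
6 | ethyl (3Z)-5-hydroxy-4-methyl-3-(prop-2-en-1-yl)pent-3-enoate | CCOC(=O)C/C(CC=C)=C(C)\CO | intermediate (not isolated)
7 | 5-methyl-4-(prop-2-en-1-yl)-3,6-dihydro-2H-pyran-2-one | O=C1CC(CC=C)=C(C)CO1 | intermediate
8 | (3Z)-5-hydroxy-N-methoxy-N,4-dimethyl-3-(prop-2-en-1-yl)pent-3-enamide | CON(C)C(=O)C/C(CC=C)=C(C)\CO | intermediate
9 | 2-[(2S,3R)-3-(hydroxymethyl)-3-methyl-2-(prop-2-en-1-yl)oxiran-2-yl]-N-methoxy-N-methylacetamide | C=CC[C@@]1(CC(=O)N(C)OC)O[C@]1(C)CO | intermediate
10 | 2-[(2S,3R)-3-({[tert-butyl(dimethyl)silyl]oxy}methyl)-3-methyl-2-(prop-2-en-1-yl)oxiran-2-yl]-N-methoxy-N-methylacetamide | C=CC[C@@]1(CC(=O)N(C)OC)O[C@]1(C)CO[Si](C)(C)C(C)(C)C | intermediate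
11 | 1-[(2S,3R)-3-({[tert-butyl(dimethyl)silyl]oxy}methyl)-3-methyl-2-(prop-2-en-1-yl)oxiran-2-yl]-3-methylbut-3-en-2-one | C=CC[C@@]1(CC(=O)C(C)=C)O[C@]1(C)CO[Si](C)(C)C(C)(C)C | intermediate
12 | (2R,3S)-2-({[tert-butyl(dimethyl)silyl]oxy}methyl)-2,6-dimethyl-1-oxaspiro[2.5]oct-6-en-5-one | CC1=CC[C@@]2(CC1=O)O[C@]2(C)CO[Si](C)(C)C(C)(C)C | intermediate
13 | ethyl 1-bromocyclobutane-1-carboxylate | CCOC(=O)C1(Br)CCC1 | starting material
14 | cyclobut-1-ene-1-carboxylic acid | OC(=O)C1=CCC1 | intermediate
15 | (cyclobut-1-en-1-yl)methanol | OCC1=CCC1 | intermediate
16 | tert-butyl[(cyclobut-1-en-1-yl)methoxy]dimethylsilane | CC(C)(C)[Si](C)(C)OCC1=CCC1 | intermediate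
17 | cis-anti-cis tricyclic photoadduct, bis-silyl ether (cyclobutane on the face of the oxirane oxygen) | CC(C)(C)[Si](C)(C)OC[C@@]12CC[C@@H]1[C@@]4(C)C(=O)C[C@]3(C[C@@H]24)O[C@]3(C)CO[Si](C)(C)C(C)(C)C | intermediate
18 | (2R,3S,6E,10E)-2,10-bis({[tert-butyl(dimethyl)silyl]oxy}methyl)-2,6-dimethyl-1-oxaspiro[2.9]dodeca-6,10-dien-5-one | CC(C)(C)[Si](C)(C)OC/C1=C/C[C@@]2(CC(=O)/C(C)=C/CC1)O[C@]2(C)CO[Si](C)(C)C(C)(C)C | intermediate
19 | (2R,3S,6Z,10E)-2,10-bis({[tert-butyl(dimethyl)silyl]oxy}methyl)-2,6-dimethyl-1-oxaspiro[2.9]dodeca-6,10-dien-5-one | CC(C)(C)[Si](C)(C)OC/C1=C/C[C@@]2(CC(=O)/C(C)=C\CC1)O[C@]2(C)CO[Si](C)(C)C(C)(C)C | intermediate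
20 | (2R,3S,6Z,10E)-2,10-bis(hydroxymethyl)-2,6-dimethyl-1-oxaspiro[2.9]dodeca-6,10-dien-5-one | OC/C1=C/C[C@@]2(CC(=O)/C(C)=C\CC1)O[C@]2(C)CO | intermediate
21 | diepoxy diol (C1 R, C10 R, C8 S, C11 R; Z-enone) | OC[C@]12CC/C=C(/C)C(=O)C[C@]3(C[C@H]1O2)O[C@]3(C)CO | intermediate
22 | CNP0185847.2 (diacetate of 21) | CC(=O)OC[C@]12CC/C=C(/C)C(=O)C[C@]3(C[C@H]1O2)O[C@]3(C)COC(C)=O | target

## Step count and risks

Total step count: 17. Longest linear sequence: 14 steps (steps 1–8, then 12–17); steps 9–11 form the three-step side branch to 16.

**Step 12 (key step).** The most likely failure is inefficient capture of the triplet enone. The first bond has to form either next to the methyl-bearing α-carbon or at the trisubstituted cyclobutene carbon, and the 1,4-diradical can fall apart again. On long irradiation, enone dimerisation and α-cleavage of the cyclobutyl ketone product would then take over.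

Fallback (sets out from 12 and 15, returns at 18): a temporary silicon tether makes the same two bonds intramolecularly.
- Buffered fluoride (Bu4NF, AcOH) frees the C12 alcohol of 12 to give the hydroxy enone F1.
- Alcohol 15 is silylated with excess iPr2SiCl2 and imidazole to the chlorosilane F2, which is joined to F1 to give the silylene-tethered enone–cyclobutene F3.
- Irradiation of F3 at high dilution should close C4–C5 and C1–C10 to the bridged photoadduct F4. It is drawn with the cyclobutane on the face of C11, from which the tether hangs; the face is again irrelevant.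
- Fluoride removes the silylene to give the tricyclic diol F5, and TBSCl with imidazole gives the bis-silyl ether F6, the facial diastereomer of 17.
- Thermolysis of F6 under the conditions of step 13 returns the material to 18.

**Step 13.** Two processes threaten it. The diyl may fragment through the other chair, so that the ring-trans bond ends up at C1=C10 instead of at the enone; the two chairs differ only by a few gauche interactions. The cis,trans-1,5-diene may also undergo Cope rearrangement at the temperature at which it is formed. Partial conversion with recycling addresses the second; the fallback addresses the first, and also any geometric mixture that comes from stereoisomeric photoadducts.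

Fallback (sets out from 17, returns at 20): a thermodynamic funnel through the C15 aldehyde.
- The thermolysate, in which the (6Z,10Z) bis-silyl dienone F7 would then predominate, is desilylated (Bu4NF, AcOH) to the (6Z,10Z) diol F8.
- MnO2 oxidises only the allylic C15 alcohol, giving the (6Z,10Z) aldehyde F9.
- Both ring double bonds are now conjugated. Iodine-catalysed equilibration as in step 14 should move every geometric isomer to the (6Z,10E) aldehyde F10, in which the formyl group is trans to C9. This is the usual preference of a trisubstituted enal and is the ring-cis arrangement.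
- NaBH4 at −78 °C (EtOH, CH2Cl2) reduces the aldehyde in the presence of the enone and gives 20.

**Step 16.** The likely failure is slow and poorly face-selective epoxidation if the face preferred by the tartrate catalyst is the one shielded across the ring. The titanium alkoxide could meanwhile open the acid-sensitive C8/C11 oxirane.

Fallback (sets out from 19, returns at 21): reagent control that does not need the hydroxyl group. Shi epoxidation of 19 with the D-fructose-derived ketone and KHSO5 at buffered pH should attack only the electron-rich trisubstituted C1=C10 bond, from the face that gives the (R,R)-oxirane of such alkenes. This gives the bis-silyl diepoxide F11, and buffered fluoride (Bu4NF, AcOH) then gives 21.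

**Step 3.** The likely failure is slow oxidative addition and transmetalation at the tetrasubstituted alkenyl iodide. That leaves time for protodeiodination and for the basic zinc enolate to deprotonate the γ-position of the β,γ-unsaturated ester, moving the double bond.

Fallback (sets out from 5, returns at 7): a neutral tin reagent replaces the enolate. Stille coupling of 5 with Bu3SnCH2CN (Pd(PPh3)4, PhMe, heat) should give the hydroxy nitrile F12 with retention of geometry. Treatment with HCl in MeOH and then water (Pinner reaction) lets the cis hydroxyl group add to the nitrile, and hydrolysis gives 7.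

## Further compounds

F1 | step 12 | (2R,3S)-2-(hydroxymethyl)-2,6-dimethyl-1-oxaspiro[2.5]oct-6-en-5-one | CC1=CC[C@@]2(CC1=O)O[C@]2(C)CO
F2 | step 12 | chloro[(cyclobut-1-en-1-yl)methoxy]di(propan-2-yl)silane | CC(C)[Si](Cl)(OCC1=CCC1)C(C)C
F3 | step 12 | [(cyclobut-1-en-1-yl)methoxy]{[(2R,3S)-2,6-dimethyl-5-oxo-1-oxaspiro[2.5]oct-6-en-2-yl]methoxy}di(propan-2-yl)silane | CC1=CC[C@@]2(CC1=O)O[C@]2(C)CO[Si](C(C)C)(C(C)C)OCC3=CCC3
F4 | step 12 | silylene-bridged cis-anti-cis photoadduct (cyclobutane on the face of C11) | CC(C)[Si]1(C(C)C)OC[C@]23CC[C@H]2[C@]5(C)C(=O)C[C@]4(C[C@H]35)O[C@]4(C)CO1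
F5 | step 12 | tricyclic diol (facial diastereomer of the diol of 17) | OC[C@]12CC[C@H]1[C@]4(C)C(=O)C[C@]3(C[C@H]24)O[C@]3(C)CO
F6 | step 12 | bis-silyl ether, facial diastereomer of 17 | CC(C)(C)[Si](C)(C)OC[C@]12CC[C@H]1[C@]4(C)C(=O)C[C@]3(C[C@H]24)O[C@]3(C)CO[Si](C)(C)C(C)(C)C
F7 | step 13 | (2R,3S,6Z,10Z)-2,10-bis({[tert-butyl(dimethyl)silyl]oxy}methyl)-2,6-dimethyl-1-oxaspiro[2.9]dodeca-6,10-dien-5-one | CC(C)(C)[Si](C)(C)OC/C1=C\C[C@@]2(CC(=O)/C(C)=C\CC1)O[C@]2(C)CO[Si](C)(C)C(C)(C)C
F8 | step 13 | (2R,3S,6Z,10Z)-2,10-bis(hydroxymethyl)-2,6-dimethyl-1-oxaspiro[2.9]dodeca-6,10-dien-5-one | OC/C1=C\C[C@@]2(CC(=O)/C(C)=C\CC1)O[C@]2(C)CO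
F9 | step 13 | (2R,3S,6Z,10Z)-2-(hydroxymethyl)-2,6-dimethyl-5-oxo-1-oxaspiro[2.9]dodeca-6,10-diene-10-carbaldehyde | O=C/C1=C\C[C@@]2(CC(=O)/C(C)=C\CC1)O[C@]2(C)CO
F10 | step 13 | (2R,3S,6Z,10E)-2-(hydroxymethyl)-2,6-dimethyl-5-oxo-1-oxaspiro[2.9]dodeca-6,10-diene-10-carbaldehyde | O=C/C1=C/C[C@@]2(CC(=O)/C(C)=C\CC1)O[C@]2(C)CO
F11 | step 16 | bis(tert-butyldimethylsilyl) ether of 21 | CC(C)(C)[Si](C)(C)OC[C@]12CC/C=C(/C)C(=O)C[C@]3(C[C@H]1O2)O[C@]3(C)CO[Si](C)(C)C(C)(C)C
F12 | step 3 | (3Z)-5-hydroxy-4-methyl-3-(prop-2-en-1-yl)pent-3-enenitrile | N#CC/C(CC=C)=C(C)\CO
A1 | alternative 1 | open-chain (Z)-alkenyl iodide aldehyde, bis-silyl ether | I/C(C)=C\CC/C(CO[Si](C)(C)C(C)(C)C)=C\C/C(=C(\C)CO[Si](C)(C)C(C)(C)C)CC=O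
A2 | alternative 1 | macrocyclic trienol bis-silyl ether (C6 carbinol, both configurations) | CC(C)(C)[Si](C)(C)OC/C1=C/C/C(=C(\C)CO[Si](C)(C)C(C)(C)C)CC(O)/C(C)=C\CC1
A3 | alternative 2 | macrocyclic trienone diol | OC/C1=C/C/C(=C(\C)CO)CC(=O)/C(C)=C\CC1
A4 | alternative 2 | diepoxy diol (identical with 21) | OC[C@]12CC/C=C(/C)C(=O)C[C@]3(C[C@H]1O2)O[C@]3(C)CO
A5 | alternative 3 | open-chain diepoxide with C1 vinyl group and (Z)-β-iodoenone, bis-silyl ether | C=C[C@]1(CO[Si](C)(C)C(C)(C)C)O[C@@H]1C[C@@]2(CC(=O)/C(C)=C\I)O[C@]2(C)CO[Si](C)(C)C(C)(C)C
A6 | alternative 3 | bis-silyl ether of the diepoxy ketone | CC(C)(C)[Si](C)(C)OC[C@]12CC/C=C(/C)C(=O)C[C@]3(C[C@H]1O2)O[C@]3(C)CO[Si](C)(C)C(C)(C)C
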